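**Plan**
Retrosynthesis (ring C = C1'–C5', C11 on C1'): a 1,3-proton shift takes the exocyclic C11=C1' alkene and C5'–H back to an endocyclic C1'=C5' enedione, and two chlorines are returned to C3'. The C1'–C2' bond is then cut and one carbon re-inserted between C1' and C2', which turns ring C into a chlorinated resorcinol; next the aryl–C11 bond is cut, and last the bond from C11 to the lactone carbonyl carbon of a sclareolide.
Enabling feature: in ring C the carbonyl-level carbons C2' and C4' flank C3', chlorine sits on C5' and the C11 chain on C1'. This is the pattern of a 5-alkylresorcinol that has lost the ring CH between its alkyl-bearing carbon and one C–O carbon.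
Forward: rings A and B come intact from (+)-sclareolide. The side chain is trimmed to the C11 aldehyde, the arene is joined at C11, hypochlorite contracts the arene to ring C, and dechlorination at C3' plus the proton shift finish the target.
Stereochemistry: C5, C9 and C10 come from sclareolide. C8 is inverted by acid equilibration in step 1. C5' and the E alkene are set in the last step by a chiral proton shuttle and allylic strain.

Key step: step 9

Remark: drimane numbering is used for rings A and B (C11 on C9); 1,3-bis(benzyloxy)-5-bromobenzene is taken as a catalogue compound; the C11 carbinol centre of 3, 4, 8 and 9 and the carbinol carbon of 14 are epimer mixtures that are erased later, so their SMILES carry no descriptor there.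

**Step 1**
Reactants: 1 (+)-sclareolide
Product: 2 8-epi-sclareolide (8β-oxygen, 8α-methyl, cis-fused γ-lactone)
Conditions: H2SO4 (conc.), HCO2H, rt
Reagents that add atoms: none
Why: Acid-mediated lactone epimerisation, in which protonation ionises the tertiary C8–O bond and the pendant carboxylic acid recaptures the C8 cation from the β face, the equilibrium resting on the less strained cis-fused γ-lactone, so that C8 alone is inverted while C5, C9 and C10 stay as in 1.

**Step 2**
Reactants: 2 8-epi-sclareolide
Product: 3 hydroxy lactone 11-hydroxy-8-epi-sclareolide (C11 epimer mixture)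
Conditions: KN(SiMe3)2, THF, −78 °C; 2-(phenylsulfonyl)-3-phenyloxaziridine, −78 °C; AcOH quench
Reagents that add atoms: 2-(phenylsulfonyl)-3-phenyloxaziridine, O=S(=O)(c1ccccc1)N1OC1c1ccccc1
Why: Enolate oxidation with an N-sulfonyloxaziridine, the potassium enolate of the lactone attacking the electrophilic oxygen through C11; the new C11 carbinol centre (expected mainly from the convex face of the cis-fused bicycle) needs no control because C11 becomes a trigonal aldehyde carbon in step 4.

**Step 3**
Reactants: 3 hydroxy lactone 11-hydroxy-8-epi-sclareolide
Product: 4 triol 11-(hydroxymethyl)drimane-8β,11-diol (C11 epimer mixture)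
Conditions: LiAlH4, THF, 0 °C → rt; H2O, aq NaOH
Reagents that add atoms: none
Why: Hydride reduction of a lactone to the diol, LiAlH4 opening the ring to the primary alcohol and releasing the tertiary 8β-hydroxyl without touching a ring stereocentre.

**Step 4**
Reactants: 4 triol 11-(hydroxymethyl)drimane-8β,11-diol
Product: 5 aldehyde 8β-hydroxydriman-11-al
Conditions: NaIO4, THF/H2O, rt
Reagents that add atoms: none
Why: Malaprade glycol cleavage, periodate forming its cyclic ester only with the vicinal diol of the side chain (the C8/C11 hydroxyls are a 1,3-pair and inert) and excising the former lactone carbonyl carbon as formaldehyde, which leaves C11 as the aldehyde with C9 in its equatorial, thermodynamically preferred 9β configuration.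

**Step 5**
Reactants: 5 aldehyde 8β-hydroxydriman-11-al; 6 1,3-bis(benzyloxy)-5-bromobenzene
Product: 8 diol 11-[3,5-bis(benzyloxy)phenyl]drimane-8β,11-diol (C11 epimer mixture), via aryllithium 7 (not isolated)
Conditions: 6 (2.4 equiv), n-BuLi (2.3 equiv), THF, −78 °C; then 5, −78 → −20 °C; H2O
Reagents that add atoms: none
Why: Bromine–lithium exchange followed by 1,2-addition of the aryllithium to the aldehyde, one equivalent being spent on the C8 hydroxyl (whose lithium alkoxide should resist retro-aldol cleavage at −78 °C) and the second adding to the neopentyl-type carbonyl; the C11 carbinol centre (Felkin–Anh or chelate control) is of no consequence because it is reduced to CH2 in step 7.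

**Step 6**
Reactants: 8 diol 11-[3,5-bis(benzyloxy)phenyl]drimane-8β,11-diol
Product: 9 acetate 11-[3,5-bis(benzyloxy)phenyl]-8β-hydroxydriman-11-yl acetate (C11 epimer mixture)
Conditions: Ac2O, pyridine, DMAP (cat.), rt
Reagents that add atoms: acetic anhydride, CC(=O)OC(C)=O
Why: DMAP-catalysed acylation discriminates the secondary benzylic hydroxyl from the axial tertiary C8 hydroxyl, which is not acetylated at room temperature, and turns the benzylic oxygen into a leaving group for hydrogenolysis.

**Step 7**
Reactants: 9 acetate 11-[3,5-bis(benzyloxy)phenyl]-8β-hydroxydriman-11-yl acetate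
Product: 10 resorcinol 5-(8β-hydroxydriman-11-yl)benzene-1,3-diol
Conditions: H2 (4 bar), Pd(OH)2/C, EtOH/EtOAc, rt
Reagents that add atoms: none
Why: Catalytic hydrogenolysis over palladium should cleave the two O-benzyl ethers and the benzylic C11–OAc bond in one operation, erasing the C11 stereocentre, while the tertiary alcohol and the arene are not reduced under these conditions.

**Step 8**
Reactants: 10 resorcinol 5-(8β-hydroxydriman-11-yl)benzene-1,3-diol
Product: 11 chlororesorcinol 4-chloro-5-(8β-hydroxydriman-11-yl)benzene-1,3-diol
Conditions: N-chlorosuccinimide (1.0 equiv), MeCN, 0 °C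
Reagents that add atoms: N-chlorosuccinimide, O=C1CCC(=O)N1Cl
Why: Electrophilic aromatic chlorination of the doubly activated ring, one equivalent stopping at the monochloride with the position para to one hydroxyl and ortho to the other favoured as in orcinol; the site of this first chlorine is not critical because step 9 chlorinates every free ring position.

**Step 9**
Reactants: 11 chlororesorcinol 4-chloro-5-(8β-hydroxydriman-11-yl)benzene-1,3-diol
Product: 15 2,2,4-trichloro-5-(8β-hydroxydriman-11-yl)cyclopent-4-ene-1,3-dione, via pentachlorocyclohexenedione 12 (not isolated), via cyclohexenetrione 13 (not isolated), via hydroxy acid 14 (not isolated)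
Conditions: aq NaOCl (5.5 equiv, in portions), NaH2PO4/Na2HPO4 buffer pH 7, MeCN, 0 → 20 °C, dark; 2-methyl-2-butene quench; pH 3, EtOAc extraction
Reagents that add atoms: sodium hypochlorite, [Na+].[O-]Cl
Why: Proposed new method: Hypochlorous acid chlorinates the two free ring positions of 11 and then, once more each, the carbon between the two C–O carbons and one carbon next to C1', which gives pentachlorodione 12; the ring is symmetrically chlorinated before that point, so it does not matter which ortho carbon takes the second chlorine. Water replaces the allylic gem-dichloride beside C1' (directly or in the SN2' sense, both ending in the same compound) to give the vicinal dione of 13; hydroxide adds to it and C1' moves with its bonding pair from the attacked carbonyl carbon to C2' (benzilic acid 1,2-shift; attack at the other carbonyl of the pair would lead to the same acid), so that the C1'–C2' bond is formed and the carbon between them becomes the carboxyl group of 14. Hypochlorite then oxidises the tertiary α-hydroxy acid with loss of CO2 to the C2' ketone of 15, the two water-derived oxygens leaving with the extruded carbon. The closest known reaction types are the benzilic acid ring contraction of cyclic 1,2-diones coupled with oxidative decarboxylation (rhodizonate to croconate, halogenated hydroxyquinones to cyclopentenetriones) and the appearance of 2,2,4-trichlorocyclopent-4-ene-1,3-dione when resorcinol itself is chlorinated in water, which has not been used preparatively on an alkylresorcinol. Ring C closes by contraction of the six-membered ring through a three-centre 1,2-shift and not by an end-to-end cyclisation, and no lasting stereocentre is formed (the carbinol carbon of 14 is lost again). The step needs the contraction to win over haloform-type cleavage at the carbonyls flanking the C3' gem-dichloride and over chlorination at C11; pH 7 buffering, low temperature and portionwise oxidant are set against cleavage, the C1' alkyl group blocks its own ring position, leaves the allylic gem-dichloride as the only hydrolysable one and stabilises the tetrasubstituted enedione, and the saturated decalin and tertiary alcohol are inert to hypochlorite (an O-chlorinated C8 hydroxyl would revert in step 10).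

**Step 10**
Reactants: 15 2,2,4-trichloro-5-(8β-hydroxydriman-11-yl)cyclopent-4-ene-1,3-dione
Product: 16 enedione 4-chloro-5-(8β-hydroxydriman-11-yl)cyclopent-4-ene-1,3-dione
Conditions: NaI (5 equiv), AcOH, THF, 0 °C; cold aq Na2S2O3 wash; used at once
Reagents that add atoms: none
Why: Halophilic reduction of positive halogen, iodide attacking the chlorines of the CCl2 group flanked by two carbonyls so that the 1,3-dione enolate leaves and is protonated by acetic acid, twice over, whereas the vinylic C5'–Cl bond offers no such leaving group and should stay.

**Step 11**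
Reactants: 16 enedione 4-chloro-5-(8β-hydroxydriman-11-yl)cyclopent-4-ene-1,3-dione
Product: 17 (4E,5R)-5-chloro-3-hydroxy-4-(8β-hydroxydriman-11-ylidene)cyclopent-2-en-1-one (target CNP0279879.2; ring locants C4 = C1' and C5 = C5')
Conditions: quinine or quinidine (1.1 equiv; whichever gives R at C5'), toluene, −20 → 0 °C; cold aq citric acid
Reagents that add atoms: none
Why: Proposed new method: the quinuclidine nitrogen of the cinchona base should remove a C11 proton of the neutral enedione (the vinylogous α-position of the C4' carbonyl) to give a dienolate held as a contact ion pair, and the ammonium/C9-hydroxyl array of the alkaloid returns the proton on the same face to C5' (kinetic α-protonation of a dienolate), after which the new 1,3-dione enolises between its carbonyls and rests as the quinuclidinium vinylogous carboxylate, a sink that makes the shift irreversible and shields C5'–H from exchange; the closest known reaction types are the base-mediated prototropic isomerisation of alkylmaleic to alkylidenesuccinic systems and cinchona-alkaloid proton-transfer catalysis in the isomerisation of β,γ-unsaturated butenolides; C5' (R) is to be set by the face on which the chiral ion pair delivers the proton, and the E geometry by the C9 substituent turning away from the in-plane C5'–Cl bond in the dienolate (allylic 1,3-strain).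

**Compound list**
1 | (+)-sclareolide | CC1(C)CCC[C@]2(C)[C@H]3CC(=O)O[C@]3(C)CC[C@@H]12 | starting material
2 | 8-epi-sclareolide | CC1(C)CCC[C@]2(C)[C@H]3CC(=O)O[C@@]3(C)CC[C@@H]12 | intermediate
3 | 11-hydroxy-8-epi-sclareolide (C11 epimer mixture) | CC1(C)CCC[C@]2(C)[C@H]3C(O)C(=O)O[C@@]3(C)CC[C@@H]12 | intermediate
4 | 11-(hydroxymethyl)drimane-8β,11-diol (C11 epimer mixture) | CC1(C)CCC[C@]2(C)[C@@H](C(O)CO)[C@@](C)(O)CC[C@@H]12 | intermediate
5 | 8β-hydroxydriman-11-al | CC1(C)CCC[C@]2(C)[C@@H](C=O)[C@@](C)(O)CC[C@@H]12 | intermediate
6 | 1,3-bis(benzyloxy)-5-bromobenzene | Brc1cc(OCc2ccccc2)cc(OCc2ccccc2)c1 | starting material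
7 | 3,5-bis(benzyloxy)phenyllithium (formed in the flask) | [Li]c1cc(OCc2ccccc2)cc(OCc2ccccc2)c1 | intermediate
8 | 11-[3,5-bis(benzyloxy)phenyl]drimane-8β,11-diol (C11 epimer mixture) | CC1(C)CCC[C@]2(C)[C@@H](C(O)c3cc(OCc4ccccc4)cc(OCc4ccccc4)c3)[C@@](C)(O)CC[C@@H]12 | intermediate
9 | 11-[3,5-bis(benzyloxy)phenyl]-8β-hydroxydriman-11-yl acetate (C11 epimer mixture) | CC1(C)CCC[C@]2(C)[C@@H](C(OC(C)=O)c3cc(OCc4ccccc4)cc(OCc4ccccc4)c3)[C@@](C)(O)CC[C@@H]12 | intermediate
10 | 5-(8β-hydroxydriman-11-yl)benzene-1,3-diol | CC1(C)CCC[C@]2(C)[C@@H](Cc3cc(O)cc(O)c3)[C@@](C)(O)CC[C@@H]12 | intermediate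
11 | 4-chloro-5-(8β-hydroxydriman-11-yl)benzene-1,3-diol | CC1(C)CCC[C@]2(C)[C@@H](Cc3cc(O)cc(O)c3Cl)[C@@](C)(O)CC[C@@H]12 | intermediate
12 | 2,2,4,6,6-pentachloro-5-(8β-hydroxydriman-11-yl)cyclohex-4-ene-1,3-dione (formed in the flask) | CC1(C)CCC[C@]2(C)[C@@H](CC3=C(Cl)C(=O)C(Cl)(Cl)C(=O)C3(Cl)Cl)[C@@](C)(O)CC[C@@H]12 | intermediate
13 | 3,3,5-trichloro-6-(8β-hydroxydriman-11-yl)cyclohex-5-ene-1,2,4-trione (formed in the flask) | CC1(C)CCC[C@]2(C)[C@@H](CC3=C(Cl)C(=O)C(Cl)(Cl)C(=O)C3=O)[C@@](C)(O)CC[C@@H]12 | intermediate
14 | 3,5,5-trichloro-1-hydroxy-2-(8β-hydroxydriman-11-yl)-4-oxocyclopent-2-ene-1-carboxylic acid (formed in the flask; carbinol carbon undefined) | CC1(C)CCC[C@]2(C)[C@@H](CC3=C(Cl)C(=O)C(Cl)(Cl)C3(O)C(=O)O)[C@@](C)(O)CC[C@@H]12 | intermediate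
15 | 2,2,4-trichloro-5-(8β-hydroxydriman-11-yl)cyclopent-4-ene-1,3-dione | CC1(C)CCC[C@]2(C)[C@@H](CC3=C(Cl)C(=O)C(Cl)(Cl)C3=O)[C@@](C)(O)CC[C@@H]12 | intermediate
16 | 4-chloro-5-(8β-hydroxydriman-11-yl)cyclopent-4-ene-1,3-dione | CC1(C)CCC[C@]2(C)[C@@H](CC3=C(Cl)C(=O)CC3=O)[C@@](C)(O)CC[C@@H]12 | intermediate
17 | (4E,5R)-5-chloro-3-hydroxy-4-(8β-hydroxydriman-11-ylidene)cyclopent-2-en-1-one | CC1(C)CCC[C@]2(C)[C@@H](/C=C3\C(O)=CC(=O)[C@@H]3Cl)[C@@](C)(O)CC[C@@H]12 | target

**Step count and risks**
Total step count: 11. Longest linear sequence: 11 steps (1 to 17); the aryl partner 6 is bought.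

Step 9 (most at risk). Hydroxide may cleave the ring at a carbonyl flanking the C3' gem-dichloride (haloform-type fragmentation) faster than the allylic gem-dichloride is hydrolysed and the 1,2-shift takes place, and vinylogous enolisation may lead to chlorination at C11. The fallback separates the oxidation-level change from the contraction and uses known reaction types throughout. It sets out from 11: oxidation with potassium nitrosodisulfonate (KSO3)2NO in buffered aqueous acetone (Teuber reaction; the chlorine already on the ring leaves a single free para position) should give 5-chloro-2-hydroxy-6-(8β-hydroxydriman-11-yl)-1,4-benzoquinone F1, which already carries the vicinal oxygen pair next to C1'. Two equivalents of N-chlorosuccinimide in wet MeCN chlorinate its enolised C3' twice to give trione 13, aqueous NaHCO3 brings about the benzilic acid rearrangement to 14, and Pb(OAc)4 in AcOH decarboxylates the α-hydroxy acid oxidatively to 15, where the route is rejoined.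

Step 11. The proton return at C5' may show poor facial discrimination because that carbon is remote from the drimane stereocentres; the substrate may be held unproductively as its C3' enolate; and that enolate may displace the vinylic chloride of a second molecule. The fallback gives up asymmetric induction. It sets out from 16, which is treated with DBU (1.05 equiv) in dilute THF at 0 °C, a plain base-mediated prototropic isomerisation of an alkyl-substituted enedione to its alkylidene isomer; this should give 17 together with its C5' epimer (4E,5S)-5-chloro-3-hydroxy-4-(8β-hydroxydriman-11-ylidene)cyclopent-2-en-1-one F2. The two are diastereomers and would be separated by preparative HPLC or by fractional crystallisation of their quinidine salts, the route being rejoined at 17.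

Step 7. Hydrogenolysis of the C11–O bond may stall at this neopentyl-type benzylic position once the benzyl ethers have gone, since the ring has no ortho or para donor to assist. The fallback replaces surface hydrogenolysis by a radical deoxygenation (Barton–McCombie). It sets out from 8: phenyl chlorothionoformate, pyridine and DMAP acylate the secondary hydroxyl to give O-{11-[3,5-bis(benzyloxy)phenyl]-8β-hydroxydriman-11-yl} O-phenyl carbonothioate F3; tributyltin hydride Bu3SnH with AIBN in toluene at 80 °C reduces the benzylic radical to 1,3-bis(benzyloxy)-5-(8β-hydroxydriman-11-yl)benzene F4; and H2 over Pd/C removes the two benzyl ethers to return to the route at 10.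

**Further compounds**
F1 | step 9 | 5-chloro-2-hydroxy-6-(8β-hydroxydriman-11-yl)-1,4-benzoquinone | CC1(C)CCC[C@]2(C)[C@@H](CC3=C(Cl)C(=O)C=C(O)C3=O)[C@@](C)(O)CC[C@@H]12
F2 | step 11 | (4E,5S)-5-chloro-3-hydroxy-4-(8β-hydroxydriman-11-ylidene)cyclopent-2-en-1-one | CC1(C)CCC[C@]2(C)[C@@H](/C=C3\C(O)=CC(=O)[C@H]3Cl)[C@@](C)(O)CC[C@@H]12
F3 | step 7 | O-{11-[3,5-bis(benzyloxy)phenyl]-8β-hydroxydriman-11-yl} O-phenyl carbonothioate | CC1(C)CCC[C@]2(C)[C@@H](C(OC(=S)Oc3ccccc3)c3cc(OCc4ccccc4)cc(OCc4ccccc4)c3)[C@@](C)(O)CC[C@@H]12
F4 | step 7 | 1,3-bis(benzyloxy)-5-(8β-hydroxydriman-11-yl)benzene | CC1(C)CCC[C@]2(C)[C@@H](Cc3cc(OCc4ccccc4)cc(OCc4ccccc4)c3)[C@@](C)(O)CC[C@@H]12
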